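**Plan**

1. Numbering used throughout: oxolane O1–C2(aryl)–C3–C4–C5; C9 is the CH2O carbon on C3; C7' is the benzylidene CH on C4. The retrosynthesis cuts, in this order, the acyl–O9 ester bond, the ring bond C3–C4, the ether bond O1–C5, and then the C2–vinyl and aryl–alkyne bonds.
2. Enabling feature: in the ring O1–C2–C3–C4–C5, C3 carries the C9H2–O arm and is bonded to the sp2 carbon C4 of the exocyclic C4=C7'(H)aryl unit. This is the pattern left when a C3 radical with a titanium alkoxide on C9 (from a C3–C9 epoxide) adds to a C4≡C7' aryl alkyne tethered through O1–C5.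
3. Forward: a silylated guaiacyl epoxy alcohol and a silylated 3-guaiacylpropargyl bromide are made separately and joined at O1–C5. The only ring, the oxolane, then closes by C3–C4 bond formation; acylation of O9 and global desilylation finish the chain.
4. Stereochemistry: C2 comes from a Sharpless kinetic resolution with L-(+)-DIPT. C3 comes from 1,2-induction by C2 in the ring closure (2,3-trans). The 4E alkene comes from capture of the vinyl radical on the side away from C3. The epoxide stereocentre is sacrificed.

Key step: step 8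

Assumption: in the kinetic resolution the aryl group of 4 takes the place of the usual carbinol substituent, so with L-(+)-DIPT the (R)-enantiomer should be the one epoxidised (to the erythro epoxy alcohol); if the sense proved opposite, D-(−)-DIPT would be used instead.

**Route**

Step 1
Reactants: 1 vanillin
Product: 2 4-[(tert-butyldimethylsilyl)oxy]-3-methoxybenzaldehyde
Conditions: TBSCl, imidazole, DMF, rt
Reagents that add atoms: tert-butyldimethylsilyl chloride, CC(C)(C)[Si](C)(C)Cl
Why: Silyl ether formation on a phenol masks the acidic OH before the Grignard step, and the aryl silyl ether can later be removed with buffered fluoride without touching an ester.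

Step 2
Reactants: 2 4-[(tert-butyldimethylsilyl)oxy]-3-methoxybenzaldehyde; 3 vinylmagnesium bromide
Product: 4 rac-1-[4-[(tert-butyldimethylsilyl)oxy]-3-methoxyphenyl]prop-2-en-1-ol
Conditions: CH2=CHMgBr (1.2 equiv), THF, −78 → 0 °C; sat. aq. NH4Cl
Reagents that add atoms: none
Why: Grignard 1,2-addition to an aryl aldehyde should give the racemic aryl vinyl carbinol, whose carbinol carbon becomes C2 and is resolved in the next step.

Step 3
Reactants: 4 rac-1-[4-[(tert-butyldimethylsilyl)oxy]-3-methoxyphenyl]prop-2-en-1-ol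
Product: 5 (S)-[4-[(tert-butyldimethylsilyl)oxy]-3-methoxyphenyl][(2R)-oxiran-2-yl]methanol
Conditions: Ti(OiPr)4 (0.15 equiv), L-(+)-DIPT (0.2 equiv), TBHP (0.5 equiv, isooctane), 4 Å MS, CH2Cl2, −20 °C
Reagents that add atoms: tert-butyl hydroperoxide, CC(C)(C)OO
Why: Sharpless asymmetric epoxidation run as a kinetic resolution should epoxidise (R)-4 much faster than (S)-4 and give the erythro (1S,2'R) epoxy alcohol, so the configuration of C2 is fixed here by the tartrate and the unreacted (S)-4 is removed by chromatography.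

Step 4
Reactants: 6 4-bromo-2-methoxyphenol
Product: 7 (4-bromo-2-methoxyphenoxy)(tert-butyl)dimethylsilane
Conditions: TBSCl, imidazole, DMF, rt
Reagents that add atoms: tert-butyldimethylsilyl chloride, CC(C)(C)[Si](C)(C)Cl
Why: Silyl ether formation on the phenol gives the same protecting group on both guaiacyl rings, so one fluoride step can release all phenols at the end.

Step 5
Reactants: 7 (4-bromo-2-methoxyphenoxy)(tert-butyl)dimethylsilane; 8 propargyl alcohol
Product: 9 3-[4-[(tert-butyldimethylsilyl)oxy]-3-methoxyphenyl]prop-2-yn-1-ol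
Conditions: PdCl2(PhCN)2 (3 mol%), P(t-Bu)3·HBF4 (6 mol%), CuI (2 mol%), i-Pr2NH, dioxane, rt → 40 °C
Reagents that add atoms: none
Why: Sonogashira coupling with the bulky electron-rich phosphine should engage the electron-rich aryl bromide near room temperature, and the amine base leaves the aryl silyl ether intact.

Step 6
Reactants: 9 3-[4-[(tert-butyldimethylsilyl)oxy]-3-methoxyphenyl]prop-2-yn-1-ol
Product: 10 tert-butyl[4-(3-bromoprop-1-yn-1-yl)-2-methoxyphenoxy]dimethylsilane
Conditions: CBr4, PPh3, CH2Cl2, 0 °C
Reagents that add atoms: carbon tetrabromide, BrC(Br)(Br)Br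
Why: The Appel reaction converts the primary propargylic alcohol into the bromide under neutral conditions that the silyl ether and the alkyne tolerate.

Step 7
Reactants: 5 (S)-[4-[(tert-butyldimethylsilyl)oxy]-3-methoxyphenyl][(2R)-oxiran-2-yl]methanol; 10 tert-butyl[4-(3-bromoprop-1-yn-1-yl)-2-methoxyphenoxy]dimethylsilane
Product: 11 (2R)-2-[(S)-[4-[(tert-butyldimethylsilyl)oxy]-3-methoxyphenyl][[3-[4-[(tert-butyldimethylsilyl)oxy]-3-methoxyphenyl]prop-2-yn-1-yl]oxy]methyl]oxirane
Conditions: Ag2O (2 equiv), 4 Å MS, CH2Cl2, rt, dark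
Reagents that add atoms: none
Why: Silver(I) oxide-mediated O-alkylation (a Williamson-type etherification without free alkoxide) forms the O1–C5 bond at the oxygen of the carbinol without touching its stereocentre, and should avoid Payne rearrangement of the epoxy alcohol and alkoxide attack on the aryl silyl ethers.

Step 8
Reactants: 11 (2R)-2-[(S)-[4-[(tert-butyldimethylsilyl)oxy]-3-methoxyphenyl][[3-[4-[(tert-butyldimethylsilyl)oxy]-3-methoxyphenyl]prop-2-yn-1-yl]oxy]methyl]oxirane
Product: 12 [(2R,3S,4E)-2-[4-[(tert-butyldimethylsilyl)oxy]-3-methoxyphenyl]-4-[[4-[(tert-butyldimethylsilyl)oxy]-3-methoxyphenyl]methylidene]oxolan-3-yl]methanol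
Conditions: Cp2TiCl2 (2.5 equiv), Zn dust (6 equiv), THF, rt (green Cp2TiCl solution added dropwise to 11); then 1 M HCl, 0 °C
Reagents that add atoms: none
Why: Cp2TiCl transfers one electron to the epoxide, the C3–O bond breaks homolytically to the more substituted C3 radical with the titanium(IV) alkoxide on C9, this radical adds to C4 of the tethered aryl alkyne, and the linear α-aryl vinyl radical at C7' is reduced by a second Cp2TiCl (or takes H from THF) and protonated on work-up. The closest known reaction type is the titanocene(III)-mediated reductive epoxide opening with radical cyclisation onto alkynes (Nugent–RajanBabu conditions), which turns epoxy propargyl ethers into 3-hydroxymethyl-4-alkylidene tetrahydrofurans. The oxolane ring closes in the 5-exo-dig mode by forming C3–C4. The new C3 stereocentre is controlled by C2: in the chair-like Beckwith–Houk transition state the C2 aryl group lies pseudo-equatorial and the C9H2OTi arm on the radical carbon turns away from it, which should give the 2,3-trans (2R,3S) ring, while the former epoxide centre is erased on homolysis and has no influence. The 4E geometry should follow from capture of the vinyl radical from the C5H2 side, remote from substituted C3, which leaves the aryl group cis to C3. The step needs ring closure to outrun reduction of the C3 radical to an alkyltitanium (which would β-eliminate to a deoxygenated allyl ether); the conjugating aryl group on the alkyne speeds the addition and slow addition of Cp2TiCl keeps the Ti(III) concentration low.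

Step 9
Reactants: 13 4-hydroxybenzoic acid
Product: 15 4-[(tert-butyldimethylsilyl)oxy]benzoic acid, via bis-silylated silyl ester 14 (not isolated)
Conditions: TBSCl (2.3 equiv), imidazole, DMF, rt; then AcOH/THF/H2O, rt
Reagents that add atoms: tert-butyldimethylsilyl chloride, CC(C)(C)[Si](C)(C)Cl
Why: Exhaustive silylation followed by selective hydrolysis of the far more labile silyl ester is the usual way to an O-silyl hydroxybenzoic acid and leaves the aryl silyl ether in place.

Step 10
Reactants: 12 [(2R,3S,4E)-2-[4-[(tert-butyldimethylsilyl)oxy]-3-methoxyphenyl]-4-[[4-[(tert-butyldimethylsilyl)oxy]-3-methoxyphenyl]methylidene]oxolan-3-yl]methanol; 15 4-[(tert-butyldimethylsilyl)oxy]benzoic acid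
Product: 16 [(2R,3S,4E)-2-[4-[(tert-butyldimethylsilyl)oxy]-3-methoxyphenyl]-4-[[4-[(tert-butyldimethylsilyl)oxy]-3-methoxyphenyl]methylidene]oxolan-3-yl]methyl 4-[(tert-butyldimethylsilyl)oxy]benzoate
Conditions: DCC, DMAP (cat.), CH2Cl2, 0 °C → rt
Reagents that add atoms: none
Why: Steglich esterification acylates the only free hydroxyl (primary, on C9) under near-neutral conditions, so C2, C3 and the alkene geometry are not disturbed.

Step 11
Reactants: 16 [(2R,3S,4E)-2-[4-[(tert-butyldimethylsilyl)oxy]-3-methoxyphenyl]-4-[[4-[(tert-butyldimethylsilyl)oxy]-3-methoxyphenyl]methylidene]oxolan-3-yl]methyl 4-[(tert-butyldimethylsilyl)oxy]benzoate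
Product: 17 agastenol, [(2R,3S,4E)-2-(4-hydroxy-3-methoxyphenyl)-4-[(4-hydroxy-3-methoxyphenyl)methylidene]oxolan-3-yl]methyl 4-hydroxybenzoate
Conditions: TBAF (3.3 equiv), AcOH (3.5 equiv), THF, 0 °C
Reagents that add atoms: none
Why: Fluoride desilylation removes the three aryl silyl ethers, and the acetic acid buffer keeps the phenols protonated so that the benzoate, the C2 benzylic ether (no quinone methide opening) and the alkene should survive.

**Compound list**

1 | vanillin | COc1cc(C=O)ccc1O | starting material
2 | 4-[(tert-butyldimethylsilyl)oxy]-3-methoxybenzaldehyde | COc1cc(C=O)ccc1O[Si](C)(C)C(C)(C)C | intermediate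
3 | vinylmagnesium bromide | C=C[Mg]Br | starting material
4 | rac-1-[4-[(tert-butyldimethylsilyl)oxy]-3-methoxyphenyl]prop-2-en-1-ol | C=CC(O)c1ccc(O[Si](C)(C)C(C)(C)C)c(OC)c1 | intermediate
5 | (S)-[4-[(tert-butyldimethylsilyl)oxy]-3-methoxyphenyl][(2R)-oxiran-2-yl]methanol (erythro) | O[C@@H](c1ccc(O[Si](C)(C)C(C)(C)C)c(OC)c1)[C@H]1CO1 | intermediate
6 | 4-bromo-2-methoxyphenol | COc1cc(Br)ccc1O | starting material
7 | (4-bromo-2-methoxyphenoxy)(tert-butyl)dimethylsilane | COc1cc(Br)ccc1O[Si](C)(C)C(C)(C)C | intermediate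
8 | propargyl alcohol | C#CCO | starting material
9 | 3-[4-[(tert-butyldimethylsilyl)oxy]-3-methoxyphenyl]prop-2-yn-1-ol | COc1cc(C#CCO)ccc1O[Si](C)(C)C(C)(C)C | intermediate
10 | tert-butyl[4-(3-bromoprop-1-yn-1-yl)-2-methoxyphenoxy]dimethylsilane | COc1cc(C#CCBr)ccc1O[Si](C)(C)C(C)(C)C | intermediate
11 | (2R)-2-[(S)-[4-[(tert-butyldimethylsilyl)oxy]-3-methoxyphenyl][[3-[4-[(tert-butyldimethylsilyl)oxy]-3-methoxyphenyl]prop-2-yn-1-yl]oxy]methyl]oxirane | COc1cc(C#CCO[C@@H](c2ccc(O[Si](C)(C)C(C)(C)C)c(OC)c2)[C@H]2CO2)ccc1O[Si](C)(C)C(C)(C)C | intermediate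
12 | [(2R,3S,4E)-2-[4-[(tert-butyldimethylsilyl)oxy]-3-methoxyphenyl]-4-[[4-[(tert-butyldimethylsilyl)oxy]-3-methoxyphenyl]methylidene]oxolan-3-yl]methanol | COc1cc(/C=C2/CO[C@@H](c3ccc(O[Si](C)(C)C(C)(C)C)c(OC)c3)[C@@H]2CO)ccc1O[Si](C)(C)C(C)(C)C | intermediate
13 | 4-hydroxybenzoic acid | O=C(O)c1ccc(O)cc1 | starting material
14 | tert-butyldimethylsilyl 4-[(tert-butyldimethylsilyl)oxy]benzoate (not isolated) | CC(C)(C)[Si](C)(C)OC(=O)c1ccc(O[Si](C)(C)C(C)(C)C)cc1 | intermediate
15 | 4-[(tert-butyldimethylsilyl)oxy]benzoic acid | CC(C)(C)[Si](C)(C)Oc1ccc(C(=O)O)cc1 | intermediate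
16 | [(2R,3S,4E)-2-[4-[(tert-butyldimethylsilyl)oxy]-3-methoxyphenyl]-4-[[4-[(tert-butyldimethylsilyl)oxy]-3-methoxyphenyl]methylidene]oxolan-3-yl]methyl 4-[(tert-butyldimethylsilyl)oxy]benzoate | COc1cc(/C=C2/CO[C@@H](c3ccc(O[Si](C)(C)C(C)(C)C)c(OC)c3)[C@@H]2COC(=O)c2ccc(O[Si](C)(C)C(C)(C)C)cc2)ccc1O[Si](C)(C)C(C)(C)C | intermediate
17 | agastenol, [(2R,3S,4E)-2-(4-hydroxy-3-methoxyphenyl)-4-[(4-hydroxy-3-methoxyphenyl)methylidene]oxolan-3-yl]methyl 4-hydroxybenzoate | COc1cc(/C=C2/CO[C@@H](c3ccc(O)c(OC)c3)[C@@H]2COC(=O)c2ccc(O)cc2)ccc1O | target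

**Step count**

Total steps: 11. Longest linear sequence: 7 steps (1, 2, 3, 7, 8, 10, 11 from vanillin; the arm 4, 5, 6, 7, 8, 10, 11 from 4-bromo-2-methoxyphenol is equally long).

**Steps most likely to fail**

Step 8. The linear vinyl radical at C7' may be captured from both sides, so that alkene geometry is not controlled and the 4Z isomer forms beside 12. Premature reduction of the C3 radical and incomplete 2,3-trans induction are lesser concerns. Fallback: the geometric mixture obtained from 11 is not discarded but irradiated with visible light and a triplet sensitiser (Ir(ppy)3 or thioxanthone, MeCN, rt). Energy transfer should excite preferentially the flatter, better conjugated isomer with the aryl group next to unsubstituted C5H2, namely [(2R,3S,4Z)-2-[4-[(tert-butyldimethylsilyl)oxy]-3-methoxyphenyl]-4-[[4-[(tert-butyldimethylsilyl)oxy]-3-methoxyphenyl]methylidene]oxolan-3-yl]methanol F1, and drain it into the more twisted 12, as in contra-thermodynamic sensitised styrene isomerisations. This fallback sets out from 11 and returns at 12.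

Step 7. O-Alkylation of the hindered secondary epoxy alcohol by the bulky arylpropargyl bromide may be sluggish, with silver-assisted opening of the epoxide or decay of 10 taking over. Fallback: the aryl–alkyne bond is made after the ether bond. From 5, etherification with the small and more reactive propargyl bromide (Ag2O, CH2Cl2, or NaH, THF, 0 °C) should give the terminal alkyne (2R)-2-[(S)-[4-[(tert-butyldimethylsilyl)oxy]-3-methoxyphenyl](prop-2-yn-1-yloxy)methyl]oxirane F2. Sonogashira coupling of F2 with aryl bromide 7 under the conditions of step 5 then returns to the route at 11, and steps 5 and 6 are no longer needed.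

Step 3. The electron-rich benzylic carbinol or its epoxy alcohol may ionise on the Lewis acidic titanium catalyst (allylic transposition, solvolysis), and the enantiomers may be discriminated incompletely, which would erode the purity of C2. Fallback: the resolution is moved to an enzyme and the epoxidation to a titanium-free catalyst. From 4, lipase-catalysed transesterification (CAL-B, vinyl acetate, MTBE, rt) should acylate the (R)-enantiomer (Kazlauskas rule) to (R)-1-[4-[(tert-butyldimethylsilyl)oxy]-3-methoxyphenyl]prop-2-en-1-yl acetate F3, which is separated from (S)-4. DIBAL-H (CH2Cl2, −78 °C) releases (R)-1-[4-[(tert-butyldimethylsilyl)oxy]-3-methoxyphenyl]prop-2-en-1-ol F4. Hydroxyl-directed epoxidation (VO(acac)2 cat., TBHP, CH2Cl2, 0 °C) then gives 5 together with its threo epimer (S)-[4-[(tert-butyldimethylsilyl)oxy]-3-methoxyphenyl][(2S)-oxiran-2-yl]methanol F5. The epimers need not be separated, because the epoxide centre disappears in step 8: F5 passes through step 7 to the epoxide epimer of 11, (2S)-2-[(S)-[4-[(tert-butyldimethylsilyl)oxy]-3-methoxyphenyl][[3-[4-[(tert-butyldimethylsilyl)oxy]-3-methoxyphenyl]prop-2-yn-1-yl]oxy]methyl]oxirane F6, and F6 and 11 should give the same 12. This fallback sets out from 4 and returns at 5 (for the epimeric share, at 12).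

**Further compounds**

F1 | step 8 | [(2R,3S,4Z)-2-[4-[(tert-butyldimethylsilyl)oxy]-3-methoxyphenyl]-4-[[4-[(tert-butyldimethylsilyl)oxy]-3-methoxyphenyl]methylidene]oxolan-3-yl]methanol | COc1cc(/C=C2\CO[C@@H](c3ccc(O[Si](C)(C)C(C)(C)C)c(OC)c3)[C@@H]2CO)ccc1O[Si](C)(C)C(C)(C)C
F2 | step 7 | (2R)-2-[(S)-[4-[(tert-butyldimethylsilyl)oxy]-3-methoxyphenyl](prop-2-yn-1-yloxy)methyl]oxirane | C#CCO[C@@H](c1ccc(O[Si](C)(C)C(C)(C)C)c(OC)c1)[C@H]1CO1
F3 | step 3 | (R)-1-[4-[(tert-butyldimethylsilyl)oxy]-3-methoxyphenyl]prop-2-en-1-yl acetate | C=C[C@@H](OC(C)=O)c1ccc(O[Si](C)(C)C(C)(C)C)c(OC)c1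
F4 | step 3 | (R)-1-[4-[(tert-butyldimethylsilyl)oxy]-3-methoxyphenyl]prop-2-en-1-ol | C=C[C@@H](O)c1ccc(O[Si](C)(C)C(C)(C)C)c(OC)c1
F5 | step 3 | (S)-[4-[(tert-butyldimethylsilyl)oxy]-3-methoxyphenyl][(2S)-oxiran-2-yl]methanol | O[C@@H](c1ccc(O[Si](C)(C)C(C)(C)C)c(OC)c1)[C@@H]1CO1
F6 | step 3 | (2S)-2-[(S)-[4-[(tert-butyldimethylsilyl)oxy]-3-methoxyphenyl][[3-[4-[(tert-butyldimethylsilyl)oxy]-3-methoxyphenyl]prop-2-yn-1-yl]oxy]methyl]oxirane | COc1cc(C#CCO[C@@H](c2ccc(O[Si](C)(C)C(C)(C)C)c(OC)c2)[C@@H]2CO2)ccc1O[Si](C)(C)C(C)(C)C
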